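The product is read as monomer in chains divided by chains begun, so a chain's length depends on how many chains each fall of free monomer costs.

    free monomer + initiator → living end + monomer in chains (k1 = 5.1 /M/s)
    free monomer + living end → monomer in chains + living end, rate k2*[living end]*[free monomer] (k2 = 7800 /M/s)
    living end + transfer agent → dead chain (k3 = 11 /M/s)
    living end + free monomer → dead end (k4 = 2.1 /M/s)
    pre-initiator → initiator (k5 = 0.020 /s)

in all of them: free monomer 0.050 M; pre-initiator 0.10 mM; time 12 min
- alder: transfer agent 5.00 mM
- ash: transfer agent 10.0 mM

- which of the two ends with the longer chains by the average number of monomer units in a chain (chains begun, living or dead) ("neither" if they lie within 10%) (alder / ash / neither)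
- average number of monomer units in a chain (chains begun, living or dead) at the end, alder
- average number of monomer units in a chain (chains begun, living or dead) at the end, ash

In alder a living end has a half-life of 0.21 min by transfer alone, shorter than the 0.58 min half-life of the pre-initiator that feeds it, so this reckoning takes it in steady state. Each chain begun then adds the kinetic chain length: the propagation rate over the summed rates of transfer and of the step to dead end. Summed over the run, chains begun come to T·x + D. Here x is the natural logarithm of charged over remaining c(free monomer), D = 1.35 × 10⁻⁵ M is the dead ends, and T, the transfer cost, is the chains lost per e-fold fall of c(free monomer), the transfer constant times c(transfer agent) over the propagation constant: 7.05 × 10⁻⁶ M in alder and 1.41 × 10⁻⁵ M in ash.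

The propagation constant divides both terms and also reaches x through them, as the relation for x below shows, so x shifts against an error in it and the average takes up that error in part. The transfer constant and c(transfer agent) act through T, and the constant of the step to dead end through D. The initiation constant acts through x, where it stands inside a logarithm, so the average answers it weakly. The release constant matters little, since its half-life is far shorter than the run.

Late in the run, e^x ≈ G·((c(pre-initiator) − D)/T − x), with G = 184 the initiation constant times charge times time. Averaging a trial value with what it returns gives x = 6.94 for alder from trial 7, and 5.17 for ash from trial 5. The averages are then 802 and 579, so alder is longer by 38.5%, beyond the 10% margin.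

The forecast names alder, with 770 and 540, “so it starts fewer chains and ends with the longer ones”.

The flasks give alder, with 801 in alder and 557 in ash. In alder 0.083% of the charged free monomer remains, and through T that amount gives 5.00 × 10⁻⁵ M of dead chain against 4.88 × 10⁻⁵ M in the flask. The neighbour of alder charged with 0.030 M of free monomer has the same T and keeps 0.11% of its charge, which gives 4.78 × 10⁻⁵ M of dead chain against 4.64 × 10⁻⁵ M in that flask, whose average is 549.

Its constants were set for the occasion; the flask was simulated.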